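- beta: starting material 0.25 M; reagent in the second phase 0.95 equiv; the very flask that is asked about, followed so far
- flask: starting material 0.25 M; reagent in the second phase 0.950 equiv; time 8.0 h; volume of the second phase over the first 0.50

beta run (percent of the starting material charged)

| time / h | target / % | starting material / % |
|---|---|---|
| 0.667 | 8.7 | 89.1 |
| 1.33 | 15.4 | 79.3 |
| 2.00 | 18.6 | 71.5 |
| 2.50 | 19.4 | 66.3 |
| 3.00 | 20.1 | 61.8 |

(scatter of a reading: 0.5 percentage points)

- in the second phase: reagent in the second phase; everything else is in the first
- charges count per volume of the first phase; a concentration in a rate is the amount of a species over the volume of its own phase; every rate counts per litre of the first phase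
- the earlier runs hold the two phases in the same ratio of volumes as the flask asked about

- amount of target at 8.0 h, in percent of the starting material charged
- part of the starting material charged that has reacted at 8.0 h

I watch the gap in the beta flask: starting material lost minus target gained, which I read as target passing onward. From 2.00 h to 3.00 h it grows by 8.2 percentage points. Dividing that hourly growth by the mean target present gives the loss constant, 0.424 h⁻¹, an apparent pseudo-first-order constant. One turnover of target then takes 2.36 h, and 8.0 h holds 3.39 turnovers.

Starting material falls from the full charge to 61.8% by 3.00 h, so I give it 0.160 h⁻¹. Target opens with 8.7% at 0.667 h and bends near 2.00 h, inside the first turnover. My two constants put its peak at 3.69 h, at 20.9%. After that it trails the starting material down to 14.8% at 8.0 h, with 72.3% reacted. I take that conversion as high, since the fall of starting material eases.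

The forecast is lower on both, at 13% target and 66% reacted; it has target that “peaks near 20% at about 4 h”.

The flask gives 13.7% target and 60.1% reacted. Half of the reagent's transfer up to the asked time is done by 2.17 h, and half of the step from target to isomer by 3.91 h, while reagent in the reaction phase sinks from 0.0134 M at 0.800 h to 0.00356 M at 8.00 h. Counted from 4.00 h to 8.00 h on isomer plus over-reacted product, the loss constant is 0.305 h⁻¹, lower than my reading.

    target ⇌ isomer of the product (K = 6.80, k = 0.220 h⁻¹)
    starting material + reagent in the reaction phase → target (k = 15.0 M⁻¹ h⁻¹)
    reagent in the reaction phase ⇌ reagent in the second phase, rate k3*([reagent in the reaction phase] - [reagent in the second phase]/K3) per volume of the first phase (partition coefficient = 1.50, kL = 0.210 h⁻¹)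
    reagent in the reaction phase + target → over-reacted product (k = 23.0 M⁻¹ h⁻¹)

For the neighbour flask left to 15 h, my early constant counts 6.36 turnovers and the later one 4.58; my curve, drawn with the early constant, gives 5.39% target. The computed neighbour flask holds 8.21%, more than my curve, with 32.6% starting material.

All runs come from a simulation with made-up constants; scatter was added.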